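**Strategy.** In the lower (gallocatechin) unit, O1 sits on C8a and the interflavan bond sits on the neighbouring ring-A carbon C8. The route makes both bonds from one aryne spanning C8–C8a. An open-chain (1R,2S)-1,3-diarylpropane-1,2-diol monoether carrying a C8a–F bond is lithiated at C8 and loses LiF. The C2 alkoxide then closes ring C by forming O1–C8a. The C8 carbanion released opens the benzylic C4–O bond of a 2,3-trans flav-3-ene oxide (the robinetinidol unit) with inversion. One flask thus gives the chroman ring, the C4–C8 linkage and the 4α configuration; global hydrogenolysis finishes the synthesis.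

Key step: step 13

Assumption: 11 and 13 are taken as purchasable, and the sense of induction assigned to the tartrate in step 3 and to the PyOx ligand in step 9 follows the accepted facial models for these catalysts.

**Step 1**
Reactants: 1 1,3,5-trifluorobenzene
Product: 2 1,3-bis(benzyloxy)-5-fluorobenzene
Conditions: BnOH (2.1 equiv), NaH (2.2 equiv), NMP, 0 → 80 °C
Reagents that add atoms: benzyl alcohol OCc1ccccc1
Why: Twofold SNAr by sodium benzyloxide, in which the third substitution is markedly slower, so one C–F bond is kept as the handle for steps 5 and 13.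

**Step 2**
Reactants: 3 3,4,5-tris(benzyloxy)benzaldehyde
Product: 4 rac-1-[3,4,5-tris(benzyloxy)phenyl]prop-2-en-1-ol
Conditions: CH2=CHMgBr (1.2 equiv), THF, −78 → 0 °C; pH 7 buffer
Reagents that add atoms: vinylmagnesium bromide C=C[Mg]Br
Why: Grignard 1,2-addition gives the racemic secondary allylic alcohol required for kinetic resolution.

**Step 3**
Reactants: 4 rac-1-[3,4,5-tris(benzyloxy)phenyl]prop-2-en-1-ol
Product: 5 (R)-[(2S)-oxiran-2-yl][3,4,5-tris(benzyloxy)phenyl]methanol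
Conditions: Ti(OiPr)4 (0.15 equiv), diisopropyl D-(−)-tartrate (0.2 equiv), t-BuOOH (0.45 equiv), 4 Å MS, CH2Cl2, −20 °C
Reagents that add atoms: tert-butyl hydroperoxide CC(C)(C)OO
Why: Sharpless kinetic resolution, in which the D-tartrate catalyst should epoxidise the (S)-alcohol fast and erythro-selectively, so the catalyst selects the carbinol centre (later C2 of the lower unit) and sets the oxirane carbon (later C3) relative to it, while the (R)-alcohol stays behind and is separated.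

**Step 4**
Reactants: 5 (R)-[(2S)-oxiran-2-yl][3,4,5-tris(benzyloxy)phenyl]methanol
Product: 6 {(R)-[(2S)-oxiran-2-yl][3,4,5-tris(benzyloxy)phenyl]methoxy}triisopropylsilane
Conditions: TIPSOTf, 2,6-lutidine, CH2Cl2, −78 → 0 °C
Reagents that add atoms: triisopropylsilyl triflate CC(C)[Si](C(C)C)(C(C)C)OS(=O)(=O)C(F)(F)F
Why: Silylation without a free alkoxide avoids Payne rearrangement, and the bulky TIPS group is chosen because it resists O-to-O silyl migration in step 6.

**Step 5**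
Reactants: 2 1,3-bis(benzyloxy)-5-fluorobenzene; 6 {(R)-[(2S)-oxiran-2-yl][3,4,5-tris(benzyloxy)phenyl]methoxy}triisopropylsilane
Product: 8 (1R,2S)-3-[2,4-bis(benzyloxy)-6-fluorophenyl]-1-[3,4,5-tris(benzyloxy)phenyl]-1-[(triisopropylsilyl)oxy]propan-2-ol, via 2,4-bis(benzyloxy)-6-fluorophenyllithium 7 (not isolated)
Conditions: 2, n-BuLi, THF, −78 °C; then 6, BF3·OEt2, −78 °C
Reagents that add atoms: none
Why: Directed ortho-lithiation at the position flanked by F and OBn, followed at −78 °C (below the temperature of LiF loss) by BF3-promoted aryllithium opening of the terminal epoxide at CH2, which leaves both stereocentres untouched.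

**Step 6**
Reactants: 8 (1R,2S)-3-[2,4-bis(benzyloxy)-6-fluorophenyl]-1-[3,4,5-tris(benzyloxy)phenyl]-1-[(triisopropylsilyl)oxy]propan-2-ol
Product: 9 [(1R,2S)-2-(benzyloxy)-3-[2,4-bis(benzyloxy)-6-fluorophenyl]-1-[3,4,5-tris(benzyloxy)phenyl]propoxy]triisopropylsilane
Conditions: NaH, BnBr, n-Bu4NI (cat.), THF, 0 °C → rt
Reagents that add atoms: benzyl bromide BrCc1ccccc1
Why: Williamson benzylation of the secondary alkoxide, run in THF at or below room temperature so that intramolecular SNAr on the C–F bond and silyl migration stay slow.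

**Step 7**
Reactants: 9 [(1R,2S)-2-(benzyloxy)-3-[2,4-bis(benzyloxy)-6-fluorophenyl]-1-[3,4,5-tris(benzyloxy)phenyl]propoxy]triisopropylsilane
Product: 10 (1R,2S)-2-(benzyloxy)-3-[2,4-bis(benzyloxy)-6-fluorophenyl]-1-[3,4,5-tris(benzyloxy)phenyl]propan-1-ol
Conditions: TBAF, AcOH, THF, rt
Reagents that add atoms: none
Why: Acetic-acid-buffered fluoride desilylation frees the benzylic hydroxyl without generating an alkoxide that could attack the C–F bond.

**Step 8**
Reactants: 11 7-hydroxy-4H-chromen-4-one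
Product: 12 7-(benzyloxy)-4H-chromen-4-one
Conditions: BnBr, K2CO3, DMF, 60 °C
Reagents that add atoms: benzyl bromide BrCc1ccccc1
Why: Williamson O-benzylation of the phenol.

**Step 9**
Reactants: 12 7-(benzyloxy)-4H-chromen-4-one; 13 3,4,5-tris(benzyloxy)phenylboronic acid
Product: 14 (2S)-7-(benzyloxy)-2-[3,4,5-tris(benzyloxy)phenyl]chroman-4-one
Conditions: Pd(OCOCF3)2 (5 mol%), (R)-4-tert-butyl-2-(pyridin-2-yl)-4,5-dihydrooxazole (6 mol%), NH4PF6 (30 mol%), H2O (5 equiv), ClCH2CH2Cl, 60 °C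
Reagents that add atoms: none
Why: Palladium-catalysed asymmetric conjugate addition of an arylboronic acid to a chromone sets C2 under ligand control, with the (R)-ligand expected to give the (2S)-flavanone.

**Step 10**
Reactants: 14 (2S)-7-(benzyloxy)-2-[3,4,5-tris(benzyloxy)phenyl]chroman-4-one
Product: 15 (2S,4S)-7-(benzyloxy)-2-[3,4,5-tris(benzyloxy)phenyl]chroman-4-ol
Conditions: NaBH4, THF/MeOH, 0 °C
Reagents that add atoms: none
Why: Axial hydride delivery should give the 2,4-cis alcohol, whose C4 configuration is irrelevant because it is removed in step 11.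

**Step 11**
Reactants: 15 (2S,4S)-7-(benzyloxy)-2-[3,4,5-tris(benzyloxy)phenyl]chroman-4-ol
Product: 16 (2S)-7-(benzyloxy)-2-[3,4,5-tris(benzyloxy)phenyl]-2H-chromene
Conditions: Burgess reagent, toluene, 50 °C, dark
Reagents that add atoms: none
Why: Burgess dehydration under neutral conditions gives the flav-3-ene without the acid that would ionise C4 or C2 of this electron-rich system.

**Step 12**
Reactants: 16 (2S)-7-(benzyloxy)-2-[3,4,5-tris(benzyloxy)phenyl]-2H-chromene
Product: 17 (2R,3S,4S)-7-(benzyloxy)-3,4-epoxy-2-[3,4,5-tris(benzyloxy)phenyl]chromane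
Conditions: dimethyldioxirane (acetone solution), CH2Cl2, −40 → 0 °C; evaporated cold and used at once
Reagents that add atoms: dimethyldioxirane CC1(C)OO1
Why: Neutral dioxirane epoxidation should occur on the face of C3=C4 opposite to the 2-aryl group, setting C3 and giving the 2,3-trans epoxide with acetone as the only by-product.

**Step 13**
Reactants: 10 (1R,2S)-2-(benzyloxy)-3-[2,4-bis(benzyloxy)-6-fluorophenyl]-1-[3,4,5-tris(benzyloxy)phenyl]propan-1-ol; 17 (2R,3S,4S)-7-(benzyloxy)-3,4-epoxy-2-[3,4,5-tris(benzyloxy)phenyl]chromane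
Product: 21 (2R,3S,4S)-7-(benzyloxy)-4-{(2R,3S)-3,5,7-tris(benzyloxy)-2-[3,4,5-tris(benzyloxy)phenyl]chroman-8-yl}-2-[3,4,5-tris(benzyloxy)phenyl]chroman-3-ol, via C8-lithiated lithium alkoxide 18 (not isolated), via C8–C8a aryne lithium alkoxide 19 (not isolated), via 8-lithioflavan 20 (not isolated)
Conditions: 10, n-BuLi (2.05 equiv), THF, −78 °C, then −78 → −25 °C; recool to −78 °C, 17 (1.3 equiv), BF3·OEt2 (1.5 equiv); aq. NaHCO3
Reagents that add atoms: none
Why: Proposed new method: the first equivalent of n-BuLi gives the lithium alkoxide and the second removes H-8, the only ring-A proton flanked by F and OBn (18); on warming, LiF is lost across C8/C8a and the C2 alkoxide adds to C8a of aryne 19 in a 6-exo-dig closure that forms O1–C8a, completes ring C of the lower unit and leaves the carbanion on C8 (20). The closest known reaction types are the aryne ring closure of tethered heteroatom nucleophiles and the anionic benzyne cyclization followed by electrophile quench, and the capture is the BF3-promoted opening of an epoxide by an aryllithium, so each event has precedent but their union in one flask on a flavan precursor does not. Site selectivity of the closure is doubly secured, since only attack at C8a gives an unstrained six-membered ring and the 7-OBn group polarises the aryne so that negative charge builds up at C8 next to it. No stereocentre of the lower unit is touched because the alkoxide oxygen is the nucleophile, so C2 and C3 keep the configuration set in step 3. The one new stereocentre, C4 of the upper unit, is controlled by the epoxide: backside attack at the benzylic C4–O bond (activated by O1 and 7-OBn) places the aryl group trans to O-3 and cis to the 2-aryl group, the all-equatorial 4α arrangement. The step needs C8 over C6 lithiation, C–C capture over proton return and C4 over C3 opening, which the fluorine substituent, the amine-free medium and the benzylic activation of C4 are expected to provide.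

**Step 14**
Reactants: 21 (2R,3S,4S)-7-(benzyloxy)-4-{(2R,3S)-3,5,7-tris(benzyloxy)-2-[3,4,5-tris(benzyloxy)phenyl]chroman-8-yl}-2-[3,4,5-tris(benzyloxy)phenyl]chroman-3-ol
Product: 22 robinetinidol-(4α→8)-gallocatechin
Conditions: H2 (1 atm), Pd(OH)2/C, THF/MeOH/H2O, rt; filtered and freeze-dried under argon
Reagents that add atoms: none
Why: Hydrogenolysis of all ten benzyl ethers, under which the cyclic C2–O1 ethers and the interflavan C4–C8 bond of flavan oligomers are expected to survive.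

**Compound list**

1 | 1,3,5-trifluorobenzene | Fc1cc(F)cc(F)c1 | starting material
2 | 1,3-bis(benzyloxy)-5-fluorobenzene | Fc1cc(OCc2ccccc2)cc(OCc2ccccc2)c1 | intermediate
3 | 3,4,5-tris(benzyloxy)benzaldehyde | O=Cc1cc(OCc2ccccc2)c(OCc2ccccc2)c(OCc2ccccc2)c1 | starting material
4 | rac-1-[3,4,5-tris(benzyloxy)phenyl]prop-2-en-1-ol | C=CC(O)c1cc(OCc2ccccc2)c(OCc2ccccc2)c(OCc2ccccc2)c1 | intermediate
5 | (R)-[(2S)-oxiran-2-yl][3,4,5-tris(benzyloxy)phenyl]methanol | O[C@@H]([C@@H]1CO1)c1cc(OCc2ccccc2)c(OCc2ccccc2)c(OCc2ccccc2)c1 | intermediate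
6 | {(R)-[(2S)-oxiran-2-yl][3,4,5-tris(benzyloxy)phenyl]methoxy}triisopropylsilane | CC(C)[Si](C(C)C)(C(C)C)O[C@@H]([C@@H]1CO1)c1cc(OCc2ccccc2)c(OCc2ccccc2)c(OCc2ccccc2)c1 | intermediate
7 | 2,4-bis(benzyloxy)-6-fluorophenyllithium | [Li]c1c(F)cc(OCc2ccccc2)cc1OCc1ccccc1 | intermediate
8 | (1R,2S)-3-[2,4-bis(benzyloxy)-6-fluorophenyl]-1-[3,4,5-tris(benzyloxy)phenyl]-1-[(triisopropylsilyl)oxy]propan-2-ol | CC(C)[Si](C(C)C)(C(C)C)O[C@@H]([C@@H](O)Cc1c(F)cc(OCc2ccccc2)cc1OCc1ccccc1)c1cc(OCc2ccccc2)c(OCc2ccccc2)c(OCc2ccccc2)c1 | intermediate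
9 | [(1R,2S)-2-(benzyloxy)-3-[2,4-bis(benzyloxy)-6-fluorophenyl]-1-[3,4,5-tris(benzyloxy)phenyl]propoxy]triisopropylsilane | CC(C)[Si](C(C)C)(C(C)C)O[C@@H]([C@@H](OCc1ccccc1)Cc1c(F)cc(OCc2ccccc2)cc1OCc1ccccc1)c1cc(OCc2ccccc2)c(OCc2ccccc2)c(OCc2ccccc2)c1 | intermediate
10 | (1R,2S)-2-(benzyloxy)-3-[2,4-bis(benzyloxy)-6-fluorophenyl]-1-[3,4,5-tris(benzyloxy)phenyl]propan-1-ol | O[C@@H]([C@@H](OCc1ccccc1)Cc1c(F)cc(OCc2ccccc2)cc1OCc1ccccc1)c1cc(OCc2ccccc2)c(OCc2ccccc2)c(OCc2ccccc2)c1 | intermediate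
11 | 7-hydroxy-4H-chromen-4-one | O=c1ccoc2cc(O)ccc12 | starting material
12 | 7-(benzyloxy)-4H-chromen-4-one | O=c1ccoc2cc(OCc3ccccc3)ccc12 | intermediate
13 | 3,4,5-tris(benzyloxy)phenylboronic acid | OB(O)c1cc(OCc2ccccc2)c(OCc2ccccc2)c(OCc2ccccc2)c1 | starting material
14 | (2S)-7-(benzyloxy)-2-[3,4,5-tris(benzyloxy)phenyl]chroman-4-one | O(Cc1ccccc1)c1ccc2c(c1)O[C@H](c1cc(OCc3ccccc3)c(OCc3ccccc3)c(OCc3ccccc3)c1)CC2=O | intermediate
15 | (2S,4S)-7-(benzyloxy)-2-[3,4,5-tris(benzyloxy)phenyl]chroman-4-ol (2,4-cis) | O(Cc1ccccc1)c1ccc2c(c1)O[C@H](c1cc(OCc3ccccc3)c(OCc3ccccc3)c(OCc3ccccc3)c1)C[C@@H]2O | intermediate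
16 | (2S)-7-(benzyloxy)-2-[3,4,5-tris(benzyloxy)phenyl]-2H-chromene | O(Cc1ccccc1)c1ccc2c(c1)O[C@H](c1cc(OCc3ccccc3)c(OCc3ccccc3)c(OCc3ccccc3)c1)C=C2 | intermediate
17 | (2R,3S,4S)-7-(benzyloxy)-3,4-epoxy-2-[3,4,5-tris(benzyloxy)phenyl]chromane (epoxide trans to the 2-aryl group) | O(Cc1ccccc1)c1ccc2c(c1)O[C@H](c1cc(OCc3ccccc3)c(OCc3ccccc3)c(OCc3ccccc3)c1)[C@H]1O[C@@H]21 | intermediate
18 | lithium (1R,2S)-2-(benzyloxy)-3-[2,4-bis(benzyloxy)-6-fluoro-5-lithiophenyl]-1-[3,4,5-tris(benzyloxy)phenyl]propan-1-olate (lithiated at the future C8) | [Li]O[C@@H]([C@@H](OCc1ccccc1)Cc1c(F)c([Li])c(OCc2ccccc2)cc1OCc1ccccc1)c1cc(OCc2ccccc2)c(OCc2ccccc2)c(OCc2ccccc2)c1 | intermediate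
19 | lithium alkoxide of the 3,5-bis(benzyloxy)aryne formed across the future C8–C8a bond | [Li]O[C@@H]([C@@H](OCc1ccccc1)CC1=C(OCc2ccccc2)C=C(OCc2ccccc2)C#C1)c1cc(OCc2ccccc2)c(OCc2ccccc2)c(OCc2ccccc2)c1 | intermediate
20 | (2R,3S)-3,5,7-tris(benzyloxy)-2-[3,4,5-tris(benzyloxy)phenyl]chroman-8-yllithium | [Li]c1c(OCc2ccccc2)cc(OCc2ccccc2)c2c1O[C@H](c1cc(OCc3ccccc3)c(OCc3ccccc3)c(OCc3ccccc3)c1)[C@@H](OCc1ccccc1)C2 | intermediate
21 | (2R,3S,4S)-7-(benzyloxy)-4-{(2R,3S)-3,5,7-tris(benzyloxy)-2-[3,4,5-tris(benzyloxy)phenyl]chroman-8-yl}-2-[3,4,5-tris(benzyloxy)phenyl]chroman-3-ol | O(Cc1ccccc1)c1ccc2c(c1)O[C@H](c1cc(OCc3ccccc3)c(OCc3ccccc3)c(OCc3ccccc3)c1)[C@@H](O)[C@@H]2c1c(OCc2ccccc2)cc(OCc2ccccc2)c2c1O[C@H](c1cc(OCc3ccccc3)c(OCc3ccccc3)c(OCc3ccccc3)c1)[C@@H](OCc1ccccc1)C2 | intermediate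
22 | robinetinidol-(4α→8)-gallocatechin | Oc1ccc2c(c1)O[C@H](c1cc(O)c(O)c(O)c1)[C@@H](O)[C@@H]2c1c(O)cc(O)c2c1O[C@H](c1cc(O)c(O)c(O)c1)[C@@H](O)C2 | target

**Step count and risks**

Total step count: 14. Longest linear sequence: 8 steps (steps 2–7, 13 and 14, from aldehyde 3).

Steps most likely to fail:

1. Step 13 (Proposed new method). Possible failures are proton return to C8 or competing lithiation at C6, intermolecular capture of the aryne, and Lewis-acid-triggered rearrangement of the epoxide before the C–C bond forms. The fallback uses known chemistry and sets out from 10. Ring C is closed by intramolecular SNAr of the potassium alkoxide on the C8a–F bond (KH, 18-crown-6, THF, 0 °C → rt), giving (2R,3S)-3,5,7-tris(benzyloxy)-2-[3,4,5-tris(benzyloxy)phenyl]chromane F1. NBS (CH2Cl2, −78 → 0 °C) is expected to brominate C8 selectively, as is usual for 5,7-di-O-benzylflavans, giving (2R,3S)-3,5,7-tris(benzyloxy)-8-bromo-2-[3,4,5-tris(benzyloxy)phenyl]chromane F2. Bromine–lithium exchange (n-BuLi, THF, −78 °C) then returns the route at aryllithium 20, which is carried on with 17 and BF3·OEt2 to 21.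

2. Step 12. Possible failures are rearrangement or ring opening of the very electron-rich benzylic epoxide during its formation or concentration, and incomplete facial selectivity. The fallback avoids the epoxide and sets out from 14, using aryllithium 20 generated as in step 13. Addition of 20 to ketone 14 (THF, −78 °C) gives 7-(benzyloxy)-4-{(2R,3S)-3,5,7-tris(benzyloxy)-2-[3,4,5-tris(benzyloxy)phenyl]chroman-8-yl}-2-[3,4,5-tris(benzyloxy)phenyl]chroman-4-ol F3 as a C4 epimer mixture. Burgess dehydration gives (2S)-7-(benzyloxy)-4-{(2R,3S)-3,5,7-tris(benzyloxy)-2-[3,4,5-tris(benzyloxy)phenyl]chroman-8-yl}-2-[3,4,5-tris(benzyloxy)phenyl]-2H-chromene F4. Hydroboration–oxidation (BH3·THF; NaOH, H2O2) on the face opposite to the 2-aryl group places 3-OH trans to that group and, by syn addition, H-4 on the same face, which returns the route at 21.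

3. Step 9. Possible failures are sluggish addition to the electron-rich chromone, protodeboronation of the boronic acid, and insufficient enantioselectivity. The fallback sets out from 3. Claisen–Schmidt condensation of 3 with 1-[4-(benzyloxy)-2-hydroxyphenyl]ethan-1-one F5 (KOH, EtOH) gives (E)-1-[4-(benzyloxy)-2-hydroxyphenyl]-3-[3,4,5-tris(benzyloxy)phenyl]prop-2-en-1-one F6. Cyclisation (NaOAc, EtOH, reflux) gives rac-7-(benzyloxy)-2-[3,4,5-tris(benzyloxy)phenyl]chroman-4-one F7. Kinetic resolution by asymmetric transfer hydrogenation (RuCl[(S,S)-TsDPEN](p-cymene), HCO2H/Et3N, the antipode expected to reduce the (2S)-ketone) gives the cis-alcohol directly and returns the route at 15; unreduced (2R)-ketone is separated.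

**Further compounds**

F1 | step 13 | (2R,3S)-3,5,7-tris(benzyloxy)-2-[3,4,5-tris(benzyloxy)phenyl]chromane | c1c(OCc2ccccc2)cc(OCc2ccccc2)c2c1O[C@H](c1cc(OCc3ccccc3)c(OCc3ccccc3)c(OCc3ccccc3)c1)[C@@H](OCc1ccccc1)C2
F2 | step 13 | (2R,3S)-3,5,7-tris(benzyloxy)-8-bromo-2-[3,4,5-tris(benzyloxy)phenyl]chromane | Brc1c(OCc2ccccc2)cc(OCc2ccccc2)c2c1O[C@H](c1cc(OCc3ccccc3)c(OCc3ccccc3)c(OCc3ccccc3)c1)[C@@H](OCc1ccccc1)C2
F3 | step 12 | 7-(benzyloxy)-4-{(2R,3S)-3,5,7-tris(benzyloxy)-2-[3,4,5-tris(benzyloxy)phenyl]chroman-8-yl}-2-[3,4,5-tris(benzyloxy)phenyl]chroman-4-ol (2S, C4 epimers) | O(Cc1ccccc1)c1ccc2c(c1)O[C@H](c1cc(OCc3ccccc3)c(OCc3ccccc3)c(OCc3ccccc3)c1)CC2(O)c1c(OCc2ccccc2)cc(OCc2ccccc2)c2c1O[C@H](c1cc(OCc3ccccc3)c(OCc3ccccc3)c(OCc3ccccc3)c1)[C@@H](OCc1ccccc1)C2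
F4 | step 12 | (2S)-7-(benzyloxy)-4-{(2R,3S)-3,5,7-tris(benzyloxy)-2-[3,4,5-tris(benzyloxy)phenyl]chroman-8-yl}-2-[3,4,5-tris(benzyloxy)phenyl]-2H-chromene | O(Cc1ccccc1)c1ccc2c(c1)O[C@H](c1cc(OCc3ccccc3)c(OCc3ccccc3)c(OCc3ccccc3)c1)C=C2c1c(OCc2ccccc2)cc(OCc2ccccc2)c2c1O[C@H](c1cc(OCc3ccccc3)c(OCc3ccccc3)c(OCc3ccccc3)c1)[C@@H](OCc1ccccc1)C2
F5 | step 9 | 1-[4-(benzyloxy)-2-hydroxyphenyl]ethan-1-one | CC(=O)c1ccc(OCc2ccccc2)cc1O
F6 | step 9 | (E)-1-[4-(benzyloxy)-2-hydroxyphenyl]-3-[3,4,5-tris(benzyloxy)phenyl]prop-2-en-1-one | O=C(/C=C/c1cc(OCc2ccccc2)c(OCc2ccccc2)c(OCc2ccccc2)c1)c1ccc(OCc2ccccc2)cc1O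
F7 | step 9 | rac-7-(benzyloxy)-2-[3,4,5-tris(benzyloxy)phenyl]chroman-4-one | O(Cc1ccccc1)c1ccc2c(c1)OC(c1cc(OCc3ccccc3)c(OCc3ccccc3)c(OCc3ccccc3)c1)CC2=O
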